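**Retrosynthetic overview**

1. The target is reached by hydrogenolysis of its tris(benzyl ether); nothing else changes after the ring is closed.
2. Lactone ring B (C1, O2, C3, C4, C4a, C8a) is closed last, on a preformed ester, by forming C3–C4: an enantioselective nickel hydride hydroalkylation joins the enol ester carbon (future C3) to the ortho benzylic bromide carbon (future C4). Ring A is bought.
3. Enabling feature: C3 is a carbinol carbon acylated through O2 by the C1 carboxyl, and that carboxyl sits on ring A ortho to the C4 methylene. The same ester therefore steers Ni–H to C3 (acyloxy chelate) and holds the benzylic carbon within reach for six-membered closure.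
4. The enol ester comes from Ru-catalysed anti-Markovnikov addition of a 2-(silyloxymethyl)benzoic acid to a terminal alkyne, then silyl ether to bromide. The acid comes from 3,5-bis(benzyloxy)benzyl alcohol (bromination, silylation, Br/Li exchange and CO2).
5. The alkyne comes from (S)-1,2-epoxybutane and oct-1-yne (epoxide opening, acetylene zipper, benzylation). The (9'S) centre is bought; the (3R) centre is made by the catalyst.

Key step: step 9

The route is written for whichever antipode of the bis(oxazoline) ligand, 2,2'-(propane-2,2-diyl)bis(4-benzyl-4,5-dihydrooxazole) (Bn-BOX), delivers (3R) in step 9. The sense of induction would be checked on a model enol ester.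

**Route**

Step 1
Reactants: 1 (S)-1,2-epoxybutane; 2 oct-1-yne
Product: 4 (S)-dodec-5-yn-3-ol, via lithium oct-1-yn-1-ide 3 (not isolated)
Conditions: 2, n-BuLi, THF, −78 °C; BF3·OEt2; then 1, −78 °C; then H2O
Reagents that add atoms: none
Why: BF3-promoted opening of a terminal epoxide by a lithium acetylide (Yamaguchi–Hirao alkynylation) is an SN2 attack at the unsubstituted carbon, so the (S) carbinol centre of 1 is carried over untouched.

Step 2
Reactants: 4 (S)-dodec-5-yn-3-ol
Product: 6 (S)-dodec-11-yn-3-ol, via dipotassium alkoxide acetylide 5 (not isolated)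
Conditions: KH, H2N(CH2)3NH2, 0 °C → rt; then H2O
Reagents that add atoms: none
Why: the acetylene zipper (potassium 3-aminopropylamide isomerisation) should walk the triple bond by propargyl–allenyl proton shifts to the chain end, where the terminal acetylide is the thermodynamic sink; the alkoxide-bearing carbon is not deprotonated, so its configuration is kept.

Step 3
Reactants: 6 (S)-dodec-11-yn-3-ol
Product: 8 (S)-10-(benzyloxy)dodec-1-yne, via sodium (S)-dodec-11-yn-3-olate 7 (not isolated)
Conditions: NaH (1.05 equiv), THF, 0 °C; BnBr, n-Bu4NI (cat.), 0 °C → rt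
Reagents that add atoms: benzyl bromide, BrCc1ccccc1
Why: Williamson etherification; with one equivalent of NaH the alkoxide forms in preference to the far less acidic alkyne C–H, and the stereocentre is not involved.

Step 4
Reactants: 9 [3,5-bis(benzyloxy)phenyl]methanol
Product: 10 [3,5-bis(benzyloxy)-2-bromophenyl]methanol
Conditions: NBS (1.0 equiv), MeCN, 0 °C
Reagents that add atoms: N-bromosuccinimide, O=C1CCC(=O)N1Br
Why: electrophilic aromatic bromination should go to C2, which is ortho and para to the two ether oxygens and less hindered than C4 between them; one equivalent limits dibromination.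

Step 5
Reactants: 10 [3,5-bis(benzyloxy)-2-bromophenyl]methanol
Product: 11 {[3,5-bis(benzyloxy)-2-bromobenzyl]oxy}(tert-butyl)dimethylsilane
Conditions: TBSCl, imidazole, DMF, rt
Reagents that add atoms: tert-butyldimethylsilyl chloride, CC(C)(C)[Si](C)(C)Cl
Why: standard silylation of a primary alcohol; the silyl ether keeps the later carboxylic acid from lactonising to the phthalide.

Step 6
Reactants: 11 {[3,5-bis(benzyloxy)-2-bromobenzyl]oxy}(tert-butyl)dimethylsilane
Product: 14 2,4-bis(benzyloxy)-6-{[(tert-butyldimethylsilyl)oxy]methyl}benzoic acid, via aryllithium 12 (not isolated), via lithium carboxylate 13 (not isolated)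
Conditions: n-BuLi (1.05 equiv), THF, −78 °C; CO2, −78 → 0 °C; then aq. HCl to pH 4, 0 °C
Reagents that add atoms: carbon dioxide, O=C=O
Why: bromine–lithium exchange followed by carboxylation; at −78 °C exchange should outrun benzylic deprotonation and O→C silyl migration, and the aryllithium is trapped by CO2 at the carbon that becomes C8a.

Step 7
Reactants: 14 2,4-bis(benzyloxy)-6-{[(tert-butyldimethylsilyl)oxy]methyl}benzoic acid; 8 (S)-10-(benzyloxy)dodec-1-yne
Product: 15 (1Z,10S)-10-(benzyloxy)dodec-1-en-1-yl 2,4-bis(benzyloxy)-6-{[(tert-butyldimethylsilyl)oxy]methyl}benzoate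
Conditions: [RuCl2(p-cymene)]2 (2 mol %), P(4-ClC6H4)3 (6 mol %), DMAP (8 mol %), toluene, 60 °C
Reagents that add atoms: none
Why: Ru-catalysed anti-Markovnikov hydro-oxycarbonylation of a terminal alkyne through a ruthenium vinylidene; the carboxylate adds to the vinylidene carbon to give the (Z)-alk-1-enyl ester under near-neutral conditions that spare silyl and benzyl ethers.

Step 8
Reactants: 15 (1Z,10S)-10-(benzyloxy)dodec-1-en-1-yl 2,4-bis(benzyloxy)-6-{[(tert-butyldimethylsilyl)oxy]methyl}benzoate
Product: 16 (1Z,10S)-10-(benzyloxy)dodec-1-en-1-yl 2,4-bis(benzyloxy)-6-(bromomethyl)benzoate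
Conditions: Ph3PBr2 (1.3 equiv), CH2Cl2, 0 °C → rt
Reagents that add atoms: triphenylphosphine dibromide, BrP(Br)(c1ccccc1)(c1ccccc1)c1ccccc1
Why: direct silyl ether to bromide exchange with Ph3PBr2 (Appel-type activation of oxygen at phosphorus, then SN2 by bromide at the benzylic carbon) never liberates the free benzylic hydroxyl, which would otherwise attack the activated enol ester and give the phthalide.

Step 9
Reactants: 16 (1Z,10S)-10-(benzyloxy)dodec-1-en-1-yl 2,4-bis(benzyloxy)-6-(bromomethyl)benzoate
Product: 17 (3R)-6,8-bis(benzyloxy)-3-[(9S)-9-(benzyloxy)undecyl]-3,4-dihydro-1H-isochromen-1-one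
Conditions: NiBr2(dme) (10 mol %), the appropriate Bn-BOX enantiomer (12 mol %), (MeO)2MeSiH (2.5 equiv, slow addition), KF (2.5 equiv), DMA/t-BuOH, 0.01 M, 0 °C → rt
Reagents that add atoms: none
Why: Proposed new method: a bis(oxazoline)-ligated nickel hydride, formed from NiBr2(dme), silane and fluoride, should add across the enol ester C=C with nickel on the acyloxy-bearing carbon (future C3), guided by coordination of the ester carbonyl, while low-valent nickel abstracts bromine from the ortho CH2Br to give the benzylic radical (future C4); capture of that radical at the same nickel and C(sp3)–C(sp3) reductive elimination from trivalent nickel form the C3–C4 bond. The closest known reaction type is the intermolecular nickel-hydride-catalysed enantioselective hydroalkylation of enol esters and enamides with alkyl halides, which gives esters of chiral dialkyl carbinols; ring closure with a tethered benzylic halide is not known. Ring B closes by reductive elimination from a seven-membered nickelacycle (formally a 6-exo attack of the benzylic carbon on the enol ester carbon), which needs the ester to turn into its lactone-like s-cis rotamer, a turn eased by the two ortho substituents that already twist the aroyl group. The new C3 centre is set by the chiral ligand at nickel in the bond-forming event, after reversible hydrometalation, so (Z)- and (E)-enol ester and both alkene faces should converge on (3R); the (9'S) centre eight methylenes away should have no influence. The step needs regioselective hydrometalation (secured by the acyloxy chelate) and ring closure ahead of hydrodebromination or dimerisation of the benzylic bromide (secured by intramolecularity, high dilution and slow silane addition).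

Step 10
Reactants: 17 (3R)-6,8-bis(benzyloxy)-3-[(9S)-9-(benzyloxy)undecyl]-3,4-dihydro-1H-isochromen-1-one
Product: 18 (3R)-6,8-dihydroxy-3-[(9S)-9-hydroxyundecyl]-3,4-dihydro-1H-isochromen-1-one
Conditions: H2 (1 atm), Pd/C (10 wt %), EtOAc/MeOH, rt
Reagents that add atoms: none
Why: hydrogenolysis of the two aryl benzyl ethers and the secondary benzyl ether over Pd/C; the lactone C3–O bond is homobenzylic and should stay, and no stereocentre is touched.

**Compound list**

1 | (S)-1,2-epoxybutane | CC[C@H]1CO1 | starting material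
2 | oct-1-yne | C#CCCCCCC | starting material
3 | lithium oct-1-yn-1-ide | [Li]C#CCCCCCC | intermediate
4 | (S)-dodec-5-yn-3-ol | CC[C@H](O)CC#CCCCCCC | intermediate
5 | dipotassium (S)-dodec-11-yn-12-id-3-olate (alkoxide acetylide) | [K+].[K+].CC[C@H]([O-])CCCCCCCC#[C-] | intermediate
6 | (S)-dodec-11-yn-3-ol | CC[C@H](O)CCCCCCCC#C | intermediate
7 | sodium (S)-dodec-11-yn-3-olate | [Na+].CC[C@H]([O-])CCCCCCCC#C | intermediate
8 | (S)-10-(benzyloxy)dodec-1-yne | CC[C@H](OCc1ccccc1)CCCCCCCC#C | intermediate
9 | [3,5-bis(benzyloxy)phenyl]methanol | OCc1cc(OCc2ccccc2)cc(OCc2ccccc2)c1 | starting material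
10 | [3,5-bis(benzyloxy)-2-bromophenyl]methanol | OCc1cc(OCc2ccccc2)cc(OCc2ccccc2)c1Br | intermediate
11 | {[3,5-bis(benzyloxy)-2-bromobenzyl]oxy}(tert-butyl)dimethylsilane | CC(C)(C)[Si](C)(C)OCc1cc(OCc2ccccc2)cc(OCc2ccccc2)c1Br | intermediate
12 | [2,4-bis(benzyloxy)-6-{[(tert-butyldimethylsilyl)oxy]methyl}phenyl]lithium | CC(C)(C)[Si](C)(C)OCc1cc(OCc2ccccc2)cc(OCc2ccccc2)c1[Li] | intermediate
13 | lithium 2,4-bis(benzyloxy)-6-{[(tert-butyldimethylsilyl)oxy]methyl}benzoate | [Li+].CC(C)(C)[Si](C)(C)OCc1cc(OCc2ccccc2)cc(OCc2ccccc2)c1C(=O)[O-] | intermediate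
14 | 2,4-bis(benzyloxy)-6-{[(tert-butyldimethylsilyl)oxy]methyl}benzoic acid | CC(C)(C)[Si](C)(C)OCc1cc(OCc2ccccc2)cc(OCc2ccccc2)c1C(=O)O | intermediate
15 | (1Z,10S)-10-(benzyloxy)dodec-1-en-1-yl 2,4-bis(benzyloxy)-6-{[(tert-butyldimethylsilyl)oxy]methyl}benzoate | CC[C@H](OCc1ccccc1)CCCCCCC/C=C\OC(=O)c1c(CO[Si](C)(C)C(C)(C)C)cc(OCc2ccccc2)cc1OCc1ccccc1 | intermediate
16 | (1Z,10S)-10-(benzyloxy)dodec-1-en-1-yl 2,4-bis(benzyloxy)-6-(bromomethyl)benzoate | CC[C@H](OCc1ccccc1)CCCCCCC/C=C\OC(=O)c1c(CBr)cc(OCc2ccccc2)cc1OCc1ccccc1 | intermediate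
17 | (3R)-6,8-bis(benzyloxy)-3-[(9S)-9-(benzyloxy)undecyl]-3,4-dihydro-1H-isochromen-1-one | CC[C@H](OCc3ccccc3)CCCCCCCC[C@@H]1Cc2cc(OCc3ccccc3)cc(OCc3ccccc3)c2C(=O)O1 | intermediate
18 | (3R)-6,8-dihydroxy-3-[(9S)-9-hydroxyundecyl]-3,4-dihydro-1H-isochromen-1-one | CC[C@H](O)CCCCCCCC[C@@H]1Cc2cc(O)cc(O)c2C(=O)O1 | target

**Step count and risks**

Total steps: 10. Longest linear sequence: 7 (steps 4–10, or steps 1–3 followed by 7–10).

Steps most likely to fail:

Step 9 (proposed new method). The benzylic bromide may be reduced or coupled between molecules faster than the nickelacycle closes, or the closure may show poor enantiofacial control. The fallback uses known chemistry, sets out from 8 and returns to the route at 17.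
- Alkyne 8 is hydroborated with dicyclohexylborane and oxidised with NaBO3·4H2O to (S)-10-(benzyloxy)dodecanal F1.
- Corey–Chaykovsky methylenation (Me3S iodide, KOt-Bu, DMSO/THF) gives 2-[(9S)-9-(benzyloxy)undecyl]oxirane F2 as both epimers at the oxirane carbon.
- Hydrolytic kinetic resolution with the (salen)Co(OAc) antipode that hydrolyses the (2S) epimer (expected to be the (R,R) complex of trivalent cobalt, 0.55 equiv H2O) should leave (2R)-2-[(9S)-9-(benzyloxy)undecyl]oxirane F3.
- Purchased 1-bromo-3,5-bis(benzyloxy)benzene F4 is converted with Mg into [3,5-bis(benzyloxy)phenyl]magnesium bromide F5. CuI-catalysed opening of F3 at its terminal carbon should give (2R,11S)-1-[3,5-bis(benzyloxy)phenyl]-11-(benzyloxy)tridecan-2-ol F6.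
- NBS in MeCN should brominate ortho to the side chain, as in step 4, giving (2R,11S)-1-[3,5-bis(benzyloxy)-2-bromophenyl]-11-(benzyloxy)tridecan-2-ol F7.
- Carbonylative lactonisation (Pd(OAc)2, dppf, CO 1 atm, Et3N, DMF, 90 °C) closes ring B through the acyl carbon and gives 17.

Step 8. The enol ester may be lost during the silyl ether to bromide exchange, by HBr addition or by acyl transfer to the benzylic oxygen with phthalide formation. The fallback installs the bromide before the enol ester exists; it sets out from 14 and returns at 16.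
- Acid 14 is silylated (TBSCl, imidazole) to tert-butyldimethylsilyl 2,4-bis(benzyloxy)-6-{[(tert-butyldimethylsilyl)oxy]methyl}benzoate F8.
- Ph3PBr2 (2.2 equiv, CH2Cl2) should convert silyl ester and silyl ether in one operation into 2,4-bis(benzyloxy)-6-(bromomethyl)benzoyl bromide F9.
- The aldehyde F1 (made from 8 as in the fallback to step 9) is deprotonated with KOt-Bu in THF at −78 °C to potassium (S)-10-(benzyloxy)dodec-1-en-1-olate F10.
- Inverse addition of F10 to F9 should give, by O-acylation, 16 together with (1E,10S)-10-(benzyloxy)dodec-1-en-1-yl 2,4-bis(benzyloxy)-6-(bromomethyl)benzoate F11. Both geometric isomers are substrates for the geometry-convergent step 9.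

Step 6. The aryllithium may undergo anionic O→C silyl migration before it is trapped, and the silyl ether may be lost with lactonisation when the carboxylate is acidified. The fallback replaces the organolithium by palladium-catalysed hydroxycarbonylation; it sets out from 11 and returns at 14 and makes no new compound (F0). Conditions: Pd(OAc)2, Xantphos, CO (1 atm), K2CO3, H2O/dioxane, 90 °C, then careful acidification to pH 4–5.

**Further compounds**

F1 | step 9 | (S)-10-(benzyloxy)dodecanal | CC[C@H](OCc1ccccc1)CCCCCCCCC=O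
F2 | step 9 | 2-[(9S)-9-(benzyloxy)undecyl]oxirane, both epimers at the oxirane carbon | CC[C@H](OCc1ccccc1)CCCCCCCCC1CO1
F3 | step 9 | (2R)-2-[(9S)-9-(benzyloxy)undecyl]oxirane | CC[C@H](OCc1ccccc1)CCCCCCCC[C@@H]1CO1
F4 | step 9 | 1-bromo-3,5-bis(benzyloxy)benzene (purchased) | Brc1cc(OCc2ccccc2)cc(OCc2ccccc2)c1
F5 | step 9 | [3,5-bis(benzyloxy)phenyl]magnesium bromide | Br[Mg]c1cc(OCc2ccccc2)cc(OCc2ccccc2)c1
F6 | step 9 | (2R,11S)-1-[3,5-bis(benzyloxy)phenyl]-11-(benzyloxy)tridecan-2-ol | CC[C@H](OCc1ccccc1)CCCCCCCC[C@@H](O)Cc1cc(OCc2ccccc2)cc(OCc2ccccc2)c1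
F7 | step 9 | (2R,11S)-1-[3,5-bis(benzyloxy)-2-bromophenyl]-11-(benzyloxy)tridecan-2-ol | CC[C@H](OCc1ccccc1)CCCCCCCC[C@@H](O)Cc1cc(OCc2ccccc2)cc(OCc2ccccc2)c1Br
F8 | step 8 | tert-butyldimethylsilyl 2,4-bis(benzyloxy)-6-{[(tert-butyldimethylsilyl)oxy]methyl}benzoate | CC(C)(C)[Si](C)(C)OCc1cc(OCc2ccccc2)cc(OCc2ccccc2)c1C(=O)O[Si](C)(C)C(C)(C)C
F9 | step 8 | 2,4-bis(benzyloxy)-6-(bromomethyl)benzoyl bromide | BrCc1cc(OCc2ccccc2)cc(OCc2ccccc2)c1C(Br)=O
F10 | step 8 | potassium (S)-10-(benzyloxy)dodec-1-en-1-olate | [K+].CC[C@H](OCc1ccccc1)CCCCCCCC=C[O-]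
F11 | step 8 | (1E,10S)-10-(benzyloxy)dodec-1-en-1-yl 2,4-bis(benzyloxy)-6-(bromomethyl)benzoate | CC[C@H](OCc1ccccc1)CCCCCCC/C=C/OC(=O)c1c(CBr)cc(OCc2ccccc2)cc1OCc1ccccc1
F0 | step 6 | none | none
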